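**Retrosynthetic overview**
- Feature: in each quinone ring the carbonyl carbon C1 lies between C2, which carries the succinate methine, and C6, which carries geranyl. A carbon tethered to the C1 oxygen therefore finds only one open ortho carbon.
- Last disconnections: both quinones come from 4-methoxyphenol rings by oxidative demethylation. The methyl esters come from N-methylamides by N-Boc activation, phenoxide-assisted lactonisation and methanolysis, with base equilibration to meso.
- Key disconnection: both methine–aryl bonds are traced back to N–O tethers, that is, a twofold [3,3] shift of the bis(enolate) of a succinyl bis(N-aryloxy-N-methylamide). The C2–C3 bond and both carboxyl carbons arrive intact from succinyl chloride.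
- The tethered precursor comes from 2-geranyl-4-methoxyphenol (4-methoxyphenol plus geraniol) by O-amination, double N-acylation and N-methylation.
- Ring order: no lasting ring is built. Both carbocycles are bought as 4-methoxyphenol, and only two transient lactone rings close and open in the ester-forming step.

Key step: step 5

Remark: the two descriptors of the target belong to one S and one R centre with identical substituents. This is the meso form, so only relative configuration has to be controlled. Geranyl stands for (2E)-3,7-dimethylocta-2,6-dien-1-yl throughout.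

**Route**

Step 1
Reactants: 1 4-methoxyphenol; 2 geraniol
Product: 3 2-geranyl-4-methoxyphenol
Conditions: acidic Al2O3, ClCH2CH2Cl, reflux; 1 in excess
Reagents that add atoms: none
Why: Surface-templated Friedel–Crafts allylation, in which phenol and allylic alcohol are co-adsorbed on the acidic Al2O3 so that the geranyl cation equivalent is handed to the carbon ortho to OH (para is blocked by OMe), the E-alkene is kept, and the excess of 1 holds back double geranylation.

Step 2
Reactants: 3 2-geranyl-4-methoxyphenol
Product: 5 O-(2-geranyl-4-methoxyphenyl)hydroxylamine, via potassium phenoxide 4 (not isolated)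
Conditions: KOtBu, DMF, 0 °C; then O-(2,4-dinitrophenyl)hydroxylamine, 0 °C → rt
Reagents that add atoms: O-(2,4-dinitrophenyl)hydroxylamine, NOc1ccc(cc1[N+](=O)[O-])[N+](=O)[O-]
Why: Electrophilic amination of a phenoxide (SN2 at nitrogen with 2,4-dinitrophenoxide as leaving group) is an established entry to O-arylhydroxylamines, no metal is present so the alkenes stay untouched, and 5 is used at once because electron-rich aryloxyamines store poorly.

Step 3
Reactants: 5 O-(2-geranyl-4-methoxyphenyl)hydroxylamine (2.2 equiv); 6 succinyl chloride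
Product: 7 N,N'-bis(2-geranyl-4-methoxyphenoxy)succinamide
Conditions: pyridine, CH2Cl2, −20 → 0 °C; 6 added slowly to 5
Reagents that add atoms: none
Why: Schotten–Baumann-type N-acylation, in which slow addition of the diacid chloride to an excess of the nucleophile with only a weak base should keep the half-acylated species from closing to the N-aryloxysuccinimide.

Step 4
Reactants: 7 N,N'-bis(2-geranyl-4-methoxyphenoxy)succinamide
Product: 8 N,N'-dimethyl-N,N'-bis(2-geranyl-4-methoxyphenoxy)succinamide
Conditions: MeI, K2CO3, DMF, 0 °C → rt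
Reagents that add atoms: iodomethane, CI
Why: N-alkylation of an O-substituted hydroxamate with a soft electrophile favours nitrogen over the carbonyl oxygen, and capping both NH groups removes the Lossen-type breakdown and the N-deprotonation that would otherwise compete in step 5.

Step 5
Reactants: 8 N,N'-dimethyl-N,N'-bis(2-geranyl-4-methoxyphenoxy)succinamide
Product: 11 meso-2,3-bis(3-geranyl-2-hydroxy-5-methoxyphenyl)-N,N'-dimethylsuccinamide, via dilithium bis(enolate) 9 (not isolated), via bis(dienone) bis(amidate) 10 (not isolated)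
Conditions: LiN(SiMe3)2 (5 equiv), THF, −78 °C, then → 0 °C; aq NH4Cl
Reagents that add atoms: none
Why: Proposed new method: an excess of LiN(SiMe3)2 charged cold converts both acyl groups into Z(O)-lithium enolates (9), in each of which Cα=C(OLi)–N–O–C1(aryl)=C6(aryl) is a six-atom array, so that on warming a charge-accelerated [3,3] shift cleaves the weak N–O bond and joins Cα to C6 to give 10, whose ring C–H is then shuffled to the heteroatoms to restore the arene before the NH4Cl quench releases 11. The closest known reaction types are the [3,3] shift of O-aryl oxime ethers (through their N-aryloxy enamine tautomers) used for benzofurans and the anionic hetero-Claisen shifts of enolates of acylated hydroxylamines; an amide enolate shifting onto an O-aryl group, twice across one succinyl unit, has not been shown. No ring is closed, since the two six-membered arrays exist only as transition states. The first methine may form with either sense because the product is meso, and the second is set by 1,2-induction: with the succinyl C2–H bond eclipsing the remaining enolate C=C (minimal allylic strain) the second arene is delivered to the face opposite the first aryl group, which corresponds to the meso relationship, and any dl isomer is carried on and corrected in step 7. The step needs ortho regioselectivity, which the geranyl group on the other ortho carbon secures, because bonding there would build a quaternary carbon in a dienone that cannot rearomatise, whereas C6 bears hydrogen. It also needs enolisation to outrun E2 loss of aryloxide at N–CH3 and attack of the released amidate or phenoxide on the second acyl group, which the higher acidity of the α-CH2 groups and the early enolisation of both ends should secure, while this base is too weak to touch the benzylic-allylic CH2 of the geranyl chains.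

Step 6
Reactants: 11 meso-2,3-bis(3-geranyl-2-hydroxy-5-methoxyphenyl)-N,N'-dimethylsuccinamide
Product: 12 meso-N,N'-bis(tert-butoxycarbonyl)-2,3-bis[2-(tert-butoxycarbonyloxy)-3-geranyl-5-methoxyphenyl]-N,N'-dimethylsuccinamide
Conditions: Boc2O (excess), DMAP (cat.), Et3N, MeCN, rt
Reagents that add atoms: di-tert-butyl dicarbonate, CC(C)(C)OC(=O)OC(=O)OC(C)(C)C
Why: DMAP-catalysed tert-butoxycarbonylation (N-Boc activation of a secondary amide) turns both amides into N-acyl carbamates and both phenols into carbonates, so that acyl transfer can later run under base, whereas the hot acid a plain N-methylamide would need for lactonisation would cyclise the o-geranylphenols to chromans.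

Step 7
Reactants: 12 meso-N,N'-bis(tert-butoxycarbonyl)-2,3-bis[2-(tert-butoxycarbonyloxy)-3-geranyl-5-methoxyphenyl]-N,N'-dimethylsuccinamide
Product: 14 dimethyl meso-2,3-bis(3-geranyl-2-hydroxy-5-methoxyphenyl)succinate, via bis(benzofuranone) 13 (not isolated)
Conditions: NaOMe, MeOH–THF, argon, 0 → 40 °C; AcOH, 0 °C
Reagents that add atoms: sodium methoxide, C[O-].[Na+]; methanol, CO
Why: Transacylation and base epimerisation in one pot, in which methoxide strips the aryl carbonates, each freed phenoxide closes 5-exo-trig on its neighbouring N-acyl carbamate and expels the carbamate anion (13), methoxide opens the lactones to the methyl esters, and the acidic methines (most acidic in the lactone form) equilibrate toward the meso diester, the more stable isomer of 2,3-diarylsuccinates because all like groups can lie anti, with any remaining dl isomer separated and resubmitted.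

Step 8
Reactants: 14 dimethyl meso-2,3-bis(3-geranyl-2-hydroxy-5-methoxyphenyl)succinate
Product: 16 dimethyl meso-2,3-bis(5-geranyl-3,6-dioxocyclohexa-1,4-dien-1-yl)succinate (target CNP0183145.1), via bis(hemiketal) 15 (not isolated)
Conditions: PhI(OAc)2 (2.2 equiv), MeCN–H2O, 0 °C
Reagents that add atoms: water, O
Why: Oxidative demethylation of a 4-methoxyphenol by a trivalent iodine reagent, in which the phenol binds to iodine, water adds at the methoxy-bearing para carbon to give 15 and methanol is lost, the phenols react far faster than the trisubstituted alkenes, and the cold, short, weakly acidic medium should leave the methine centres unenolised.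

**Compound list**
1 | 4-methoxyphenol | COc1ccc(O)cc1 | starting material
2 | geraniol | CC(C)=CCC/C(C)=C/CO | starting material
3 | 2-geranyl-4-methoxyphenol | COc1ccc(O)c(C/C=C(\C)CCC=C(C)C)c1 | intermediate
4 | potassium 2-geranyl-4-methoxyphenoxide | [K+].COc1ccc([O-])c(C/C=C(\C)CCC=C(C)C)c1 | intermediate
5 | O-(2-geranyl-4-methoxyphenyl)hydroxylamine | COc1ccc(ON)c(C/C=C(\C)CCC=C(C)C)c1 | intermediate
6 | succinyl chloride | O=C(Cl)CCC(=O)Cl | starting material
7 | N,N'-bis(2-geranyl-4-methoxyphenoxy)succinamide | O=C(CCC(=O)NOc1ccc(OC)cc1C/C=C(\C)CCC=C(C)C)NOc1ccc(OC)cc1C/C=C(\C)CCC=C(C)C | intermediate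
8 | N,N'-dimethyl-N,N'-bis(2-geranyl-4-methoxyphenoxy)succinamide | CN(Oc1ccc(OC)cc1C/C=C(\C)CCC=C(C)C)C(=O)CCC(=O)N(C)Oc1ccc(OC)cc1C/C=C(\C)CCC=C(C)C | intermediate
9 | dilithium (Z,Z)-bis(enolate) of 8 | [Li+].[Li+].CN(Oc1ccc(OC)cc1C/C=C(\C)CCC=C(C)C)/C([O-])=C/C=C(\[O-])N(C)Oc1ccc(OC)cc1C/C=C(\C)CCC=C(C)C | intermediate
10 | dilithium bis(amidate) of 2,3-bis(5-geranyl-3-methoxy-6-oxocyclohexa-2,4-dien-1-yl)-N,N'-dimethylsuccinamide (ring sp3 carbons undefined) | [Li+].[Li+].CN=C([O-])[C@H](C1C=C(OC)C=C(C/C=C(\C)CCC=C(C)C)C1=O)[C@@H](C([O-])=NC)C1C=C(OC)C=C(C/C=C(\C)CCC=C(C)C)C1=O | intermediate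
11 | meso-(2R,3S)-2,3-bis(3-geranyl-2-hydroxy-5-methoxyphenyl)-N,N'-dimethylsuccinamide | CNC(=O)[C@H](c1cc(OC)cc(C/C=C(\C)CCC=C(C)C)c1O)[C@@H](C(=O)NC)c1cc(OC)cc(C/C=C(\C)CCC=C(C)C)c1O | intermediate
12 | meso-N,N'-bis(tert-butoxycarbonyl)-2,3-bis[2-(tert-butoxycarbonyloxy)-3-geranyl-5-methoxyphenyl]-N,N'-dimethylsuccinamide | CN(C(=O)OC(C)(C)C)C(=O)[C@H](c1cc(OC)cc(C/C=C(\C)CCC=C(C)C)c1OC(=O)OC(C)(C)C)[C@@H](C(=O)N(C)C(=O)OC(C)(C)C)c1cc(OC)cc(C/C=C(\C)CCC=C(C)C)c1OC(=O)OC(C)(C)C | intermediate
13 | meso-(3R,3'S)-7,7'-digeranyl-5,5'-dimethoxy-3,3'-bi(benzofuran-2(3H)-one) | O=C1Oc2c(C/C=C(\C)CCC=C(C)C)cc(OC)cc2[C@@H]1[C@H]1C(=O)Oc2c(C/C=C(\C)CCC=C(C)C)cc(OC)cc21 | intermediate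
14 | dimethyl meso-(2R,3S)-2,3-bis(3-geranyl-2-hydroxy-5-methoxyphenyl)succinate | COC(=O)[C@H](c1cc(OC)cc(C/C=C(\C)CCC=C(C)C)c1O)[C@@H](C(=O)OC)c1cc(OC)cc(C/C=C(\C)CCC=C(C)C)c1O | intermediate
15 | dimethyl meso-2,3-bis(5-geranyl-3-hydroxy-3-methoxy-6-oxocyclohexa-1,4-dien-1-yl)succinate (hemiketal carbons undefined) | COC(=O)[C@H](C1=CC(O)(OC)C=C(C/C=C(\C)CCC=C(C)C)C1=O)[C@@H](C(=O)OC)C1=CC(O)(OC)C=C(C/C=C(\C)CCC=C(C)C)C1=O | intermediate
16 | dimethyl meso-(2R,3S)-2,3-bis(5-geranyl-3,6-dioxocyclohexa-1,4-dien-1-yl)succinate, CNP0183145.1 | COC(=O)[C@H](C1=CC(=O)C=C(C/C=C(\C)CCC=C(C)C)C1=O)[C@@H](C(=O)OC)C1=CC(=O)C=C(C/C=C(\C)CCC=C(C)C)C1=O | target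

**Step count**
Total step count: 8. Longest linear sequence: 8 steps (1 → 16).

**Steps most likely to fail**

1. Step 5 (twofold [3,3] shift).
   - What may go wrong: base-induced elimination of aryloxide at N–CH3, cyclisation of the half-rearranged species onto the second acyl group, or a second shift that stalls.
   - Approach: the fallback uses known reactions only. It makes the central C–C bond by oxidative enolate dimerisation instead of importing it with 6. It sets out from 1 (and uses 2) and comes back to the route at 14.
   - 1 is condensed with glyoxylic acid in aqueous NaOH (ortho hydroxyalkylation, para position blocked) to 2-hydroxy-2-(2-hydroxy-5-methoxyphenyl)acetic acid F1.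
   - Benzylic reduction with SnCl2 and HCl in hot AcOH, with lactonisation, gives 5-methoxybenzofuran-2(3H)-one F2.
   - MeOH with catalytic H2SO4 opens it to methyl 2-(2-hydroxy-5-methoxyphenyl)acetate F3.
   - Geraniol 2 over acidic Al2O3, as in step 1, fills the only free ortho position to give methyl 2-(3-geranyl-2-hydroxy-5-methoxyphenyl)acetate F4.
   - TBSCl and imidazole give methyl 2-[2-(tert-butyldimethylsilyloxy)-3-geranyl-5-methoxyphenyl]acetate F5.
   - LiN(iPr)2 in THF at −78 °C followed by half an equivalent of I2 (α-iodination, then SN2 by a second enolate) gives dimethyl 2,3-bis[2-(tert-butyldimethylsilyloxy)-3-geranyl-5-methoxyphenyl]succinate F6 as meso and dl forms.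
   - Bu4NF buffered with AcOH removes the silyl groups. Equilibration with NaOMe in MeOH as in step 7 then leads to 14.

2. Step 2 (O-amination).
   - What may go wrong: attack of the hindered phenoxide on the dinitroarene ring instead of at nitrogen, and N–O fragmentation of the electron-rich product during isolation.
   - Approach: the fallback forms the aryl–O bond instead of the O–N bond. It sets out from 3 and comes back at 5.
   - PhNTf2 and Et3N convert 3 into 2-geranyl-4-methoxyphenyl trifluoromethanesulfonate F7.
   - Miyaura borylation (B2pin2, Pd(dppf)Cl2, KOAc, dioxane, 80 °C) gives 2-(2-geranyl-4-methoxyphenyl)-4,4,5,5-tetramethyl-1,3,2-dioxaborolane F8.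
   - NaIO4 and NH4OAc in aqueous acetone give (2-geranyl-4-methoxyphenyl)boronic acid F9.
   - Chan–Lam coupling with N-hydroxyphthalimide (Cu(OAc)2, pyridine, molecular sieves, air, ClCH2CH2Cl, rt) gives N-(2-geranyl-4-methoxyphenoxy)phthalimide F10.
   - Hydrazine hydrate in CHCl3–MeOH releases 5.

3. Step 8 (final oxidation).
   - What may go wrong: enolisation of the methines toward quinone methide tautomers while oxidant is still present, with erosion of configuration and over-oxidation, or attack of the oxidant on the chain alkenes if the phenol oxidation is slow.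
   - Approach: the fallback separates oxidation from unmasking. It sets out from 14 and comes back at 16.
   - PhI(OAc)2 in dry MeOH at 0 °C gives the bis(quinone monoketal) dimethyl meso-2,3-bis(5-geranyl-3,3-dimethoxy-6-oxocyclohexa-1,4-dien-1-yl)succinate F11, which is purified free of oxidant.
   - F11 is then hydrolysed with aqueous oxalic acid on silica gel in CH2Cl2 to 16.

**Further compounds**
F1 | step 5 | 2-hydroxy-2-(2-hydroxy-5-methoxyphenyl)acetic acid (racemic) | COc1ccc(O)c(C(O)C(=O)O)c1
F2 | step 5 | 5-methoxybenzofuran-2(3H)-one | COc1ccc2OC(=O)Cc2c1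
F3 | step 5 | methyl 2-(2-hydroxy-5-methoxyphenyl)acetate | COC(=O)Cc1cc(OC)ccc1O
F4 | step 5 | methyl 2-(3-geranyl-2-hydroxy-5-methoxyphenyl)acetate | COC(=O)Cc1cc(OC)cc(C/C=C(\C)CCC=C(C)C)c1O
F5 | step 5 | methyl 2-[2-(tert-butyldimethylsilyloxy)-3-geranyl-5-methoxyphenyl]acetate | COC(=O)Cc1cc(OC)cc(C/C=C(\C)CCC=C(C)C)c1O[Si](C)(C)C(C)(C)C
F6 | step 5 | dimethyl 2,3-bis[2-(tert-butyldimethylsilyloxy)-3-geranyl-5-methoxyphenyl]succinate (meso form drawn) | COC(=O)[C@H](c1cc(OC)cc(C/C=C(\C)CCC=C(C)C)c1O[Si](C)(C)C(C)(C)C)[C@@H](C(=O)OC)c1cc(OC)cc(C/C=C(\C)CCC=C(C)C)c1O[Si](C)(C)C(C)(C)C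
F7 | step 2 | 2-geranyl-4-methoxyphenyl trifluoromethanesulfonate | COc1ccc(OS(=O)(=O)C(F)(F)F)c(C/C=C(\C)CCC=C(C)C)c1
F8 | step 2 | 2-(2-geranyl-4-methoxyphenyl)-4,4,5,5-tetramethyl-1,3,2-dioxaborolane | COc1ccc(B2OC(C)(C)C(C)(C)O2)c(C/C=C(\C)CCC=C(C)C)c1
F9 | step 2 | (2-geranyl-4-methoxyphenyl)boronic acid | COc1ccc(B(O)O)c(C/C=C(\C)CCC=C(C)C)c1
F10 | step 2 | N-(2-geranyl-4-methoxyphenoxy)phthalimide | COc1ccc(ON2C(=O)c3ccccc3C2=O)c(C/C=C(\C)CCC=C(C)C)c1
F11 | step 8 | dimethyl meso-2,3-bis(5-geranyl-3,3-dimethoxy-6-oxocyclohexa-1,4-dien-1-yl)succinate | COC(=O)[C@H](C1=CC(OC)(OC)C=C(C/C=C(\C)CCC=C(C)C)C1=O)[C@@H](C(=O)OC)C1=CC(OC)(OC)C=C(C/C=C(\C)CCC=C(C)C)C1=O
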